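**Assumption:** Radermachol has no stereocentres and no stereogenic double bond (the alkene carbon carries two identical methyls), so it is achiral and the "single enantiomer" requirement is moot. The SMILES shows the seven-ring enol / six-ring ketone tautomer, which is the same compound as the 5-naphthol / diketone tautomer formed in Step 3. The route is a paper design; conditions are proposed by analogy and have not been tested.

## Retrosynthetic overview

1. The isobutenyl group is unmasked last from a saturated isobutyl chain (furfurylic bromination, then loss of HBr), so no alkene has to survive the Lewis-acid step.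
2. The seven-membered ring and its benzo ring come from phthalic anhydride by double Friedel–Crafts acylation at furan C-3 and naphthalene C-4 of 2-isobutyl-5-methoxynaphtho[1,2-b]furan, with O-demethylation in the same melt.
3. The furan ring comes from an aryl propargyl ether by Claisen rearrangement and CsF-mediated cyclisation.
4. The ether comes from 4-methoxy-1-naphthol and 4-methylpent-1-yn-3-ol by Mitsunobu reaction.
5. Ring order: naphthalene (purchased) → furan (Step 2) → seven-membered ring plus benzo ring (Step 3) → side-chain alkene (Steps 4–5).

## Route

**Step 1**
Reactants: **1** 4-methoxy-1-naphthol; **2** (±)-4-methylpent-1-yn-3-ol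
Product: **3** (±)-1-methoxy-4-[(4-methylpent-1-yn-3-yl)oxy]naphthalene
Conditions: PPh3, DIAD, THF, 0 °C → rt
Reagents that add atoms: none beyond reactants 1 and 2 (PPh3 and DIAD leave no atoms)
Why: Mitsunobu etherification of an acidic naphthol with a secondary propargylic alcohol; the carbinol centre is racemic and is destroyed in Step 2, so its configuration is irrelevant.

**Step 2**
Reactants: **3**
Product: **4** 5-methoxy-2-(2-methylpropyl)naphtho[1,2-b]furan
Conditions: CsF (3–5 equiv), PhNEt2, reflux (about 215 °C), N2
Reagents that add atoms: none (isomerisation)
Why: Aryl propargyl ether Claisen rearrangement to the only free ortho position (naphthalene C-2) gives the 2-allenyl naphthol (Ar–CH=C=CH–iPr). Under CsF the naphthoxide adds to the central allene carbon to give the 2-alkylfuran rather than the chromene, so the former carbinol carbon becomes the CH2 of the isobutyl group.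

**Step 3**
Reactants: **4**; **5** phthalic anhydride
Product: **6** "dihydroradermachol": the radermachol ring system (5-hydroxynaphtho[1,2-b]furan with C-3 and C-4 bridged by an o-C6H4(CO)2 unit, drawn as the chelated enol tautomer) carrying 2-methylpropyl at furan C-2
Conditions: **5** (2–3 equiv), AlCl3/NaCl melt, 180–190 °C, 5–15 min; then ice/aq HCl
Reagents that add atoms: phthalic anhydride, O=C1OC(=O)c2ccccc12 (supplies the C8H4O2 phthaloyl unit; water is lost)
Why: Double Friedel–Crafts acylation. With furan C-2 blocked by the alkyl group, the only pair of positions the phthaloyl unit can bridge is C-4 (ortho to the C-5 oxygen) and furan C-3, which closes the seven-membered ring. The melt also cleaves the methyl ether, and the product is stabilised as an aluminium chelate until work-up.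

**Step 4**
Reactants: **6**
Product: **7** (±)-2-(1-bromo-2-methylpropyl) analogue of 6 (bromine on the furfurylic carbon)
Conditions: NBS (1.05 equiv), AIBN (cat.), PhCF3, 80–85 °C; filter off succinimide, concentrate; use crude
Reagents that add atoms: N-bromosuccinimide, O=C1CCC(=O)N1Br (adds Br)
Why: Wohl–Ziegler radical bromination is selective for the furfurylic CH2, which has the weakest C–H bond. All positions of the electron-rich furan/naphthol core are substituted, so ring bromination is not available. The new stereocentre is racemic and is removed in Step 5.

**Step 5**
Reactants: **7**
Product: **8** radermachol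
Conditions: DBU (2.5 equiv), THF, rt → 50 °C; dilute HCl work-up
Reagents that add atoms: none
Why: E2 dehydrobromination. The only β-hydrogen in 7 is the isopropyl methine, so elimination can give only the conjugated CH=C(CH3)2 alkene, with no E/Z issue. Excess base is used because the acidic chelated enol consumes one equivalent; acid work-up returns the free enol.

## Compound list

| No. | Name | SMILES | Role |
|---|---|---|---|
| 1 | 4-methoxy-1-naphthol | COc1ccc(O)c2ccccc12 | starting material |
| 2 | (±)-4-methylpent-1-yn-3-ol | CC(C)C(O)C#C | starting material |
| 3 | (±)-1-methoxy-4-[(4-methylpent-1-yn-3-yl)oxy]naphthalene | COc1ccc(OC(C#C)C(C)C)c2ccccc12 | intermediate |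
| 4 | 5-methoxy-2-(2-methylpropyl)naphtho[1,2-b]furan | COc1cc2cc(CC(C)C)oc2c2ccccc12 | intermediate |
| 5 | phthalic anhydride | O=C1OC(=O)c2ccccc12 | starting material |
| 6 | dihydroradermachol (2-isobutyl core) | CC(C)Cc1oc2c3c(c(O)c4ccccc4c(=O)c13)C(=O)c1ccccc1-2 | intermediate |
| 7 | (±)-α-bromo-dihydroradermachol | CC(C)C(Br)c1oc2c3c(c(O)c4ccccc4c(=O)c13)C(=O)c1ccccc1-2 | intermediate |
| 8 | radermachol | CC(C)=Cc1oc2c3c(c(O)c4ccccc4c(=O)c13)C(=O)c1ccccc1-2 | target |

## Summary

**Total steps:** 5. **Longest linear sequence:** 5 (Steps 1–5; phthalic anhydride enters as a purchased reagent at Step 3).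

**Steps most likely to fail, with fallbacks:**

1. **Step 3 (melt).** Risks are furan decomposition, isomerisation of the isobutyl chain, or phthalein formation under AlCl3 at 180 °C. Fallback: build the ring stepwise. Brominate 4 at C-3, do Br/Li exchange and add to phthalic anhydride to give the C-3 keto acid, close onto C-4 with TFAA or via the acid chloride and SnCl4, then remove the methyl ether with BBr3.
2. **Step 2 (Claisen/cyclisation).** The α-substituted allenyl naphthol may divert to the 2-isopropyl-2H-benzo[h]chromene. Fallback: iodinate 1 at C-2 (NIS) and make the furan by one-pot Sonogashira coupling and 5-endo-dig cyclisation with 4-methylpent-1-yne (Pd/Cu, Et3N).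
3. **Step 4 (radical bromination).** Risks are over-bromination, competing bromination at the isopropyl methine, or poor radical-chain behaviour of the coloured, chelating substrate. Fallback: make the alkene by olefination instead. Carry the 2-methyl analogue (from propargyl bromide in Step 1) through Steps 2–3, convert CH3 to CH2Br (NBS) and then to CHO (Kornblum or NMO oxidation), and finish with a Wittig reaction using Ph3P=C(CH3)2, with an extra equivalent of ylide for the acidic enol.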